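**Retrosynthetic overview**
1. The pyran ring is closed last. Target 27 comes from allylic acetate 24 by fluoride-triggered o-quinone methide formation and oxa-6π closure, and 24 comes from aldehyde 22 plus isobutenyl-MgBr.
2. The prenyl group comes from benzylic bromide 18 plus isobutenyl-MgBr (Cu). The ArCH2 and ArCHO carbons are the two ester carbons of isophthalate 13, told apart as tBu versus Me.
3. The central benzene ring comes from aromatisation of cyclohexane-1,3-dione 12. The key step to 12 is the intermolecular Michael addition of tert-butyl acetoacetate to alkylidene malonate 9, followed by Dieckmann closure.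
4. Compound 9 comes from Knoevenagel condensation of benzofuran-2-carbaldehyde 7 with dimethyl malonate, and the benzofuran comes from 2,4-dihydroxybenzaldehyde plus ethyl bromoacetate. Ring order: benzofuran, then benzene, then 2H-pyran.

Assumption: the SMILES holds no stereocentre and the aryl–benzofuranyl axis is taken as freely rotating. The target is therefore achiral and no enantioselective step is needed. TIPS = triisopropylsilyl.

**Step 1**
Reactants: 1 2,4-dihydroxybenzaldehyde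
Product: 2 4-(benzyloxy)-2-hydroxybenzaldehyde
Conditions: BnBr (1.05 equiv), NaHCO3, MeCN, 80 °C
Reagents that add atoms: benzyl bromide, BrCc1ccccc1
Why: Williamson etherification; the 2-OH is hydrogen-bonded to the aldehyde and less acidic, so a weak base benzylates only the 4-OH.

**Step 2**
Reactants: 2 4-(benzyloxy)-2-hydroxybenzaldehyde; 3 ethyl bromoacetate
Product: 5 ethyl 6-(benzyloxy)-1-benzofuran-2-carboxylate, via ethyl 2-[5-(benzyloxy)-2-formylphenoxy]acetate 4 (not isolated)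
Conditions: K2CO3, DMF, 110 °C
Reagents that add atoms: none
Why: O-alkylation followed by intramolecular aldol condensation of the aryloxyacetate onto the ortho aldehyde, with loss of water driven by formation of the aromatic furan ring.

**Step 3**
Reactants: 5 ethyl 6-(benzyloxy)-1-benzofuran-2-carboxylate
Product: 6 [6-(benzyloxy)-1-benzofuran-2-yl]methanol
Conditions: LiAlH4, THF, 0 °C
Reagents that add atoms: none
Why: Hydride reduction of the ester to the primary alcohol; the benzyl ether and the benzofuran are inert.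

**Step 4**
Reactants: 6 [6-(benzyloxy)-1-benzofuran-2-yl]methanol
Product: 7 6-(benzyloxy)-1-benzofuran-2-carbaldehyde
Conditions: MnO2, CH2Cl2, rt
Reagents that add atoms: none
Why: MnO2 oxidation of a furfuryl-type (benzylic) alcohol, which stops cleanly at the aldehyde.

**Step 5**
Reactants: 7 6-(benzyloxy)-1-benzofuran-2-carbaldehyde; 8 dimethyl malonate
Product: 9 dimethyl 2-{[6-(benzyloxy)-1-benzofuran-2-yl]methylidene}propanedioate
Conditions: piperidine (cat.), AcOH (cat.), toluene, Dean–Stark, reflux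
Reagents that add atoms: none
Why: Knoevenagel condensation driven by azeotropic removal of water; the two identical esters rule out any E/Z issue.

**Step 6 (key step)**
Reactants: 9 dimethyl 2-{[6-(benzyloxy)-1-benzofuran-2-yl]methylidene}propanedioate; 10 tert-butyl acetoacetate
Product: 12 1-tert-butyl 3-methyl 2-[6-(benzyloxy)-1-benzofuran-2-yl]-4,6-dioxocyclohexane-1,3-dicarboxylate, via 3-tert-butyl 1,1-dimethyl 2-[6-(benzyloxy)-1-benzofuran-2-yl]-4-oxopentane-1,1,3-tricarboxylate 11 (not isolated)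
Conditions: NaOMe (1.1 equiv), MeOH, 0 °C → rt, then reflux; cold 1 M HCl
Reagents that add atoms: none
Why: Intermolecular Michael addition of the acetoacetate enolate to the doubly activated alkene joins the two fragments, and Dieckmann (intramolecular Claisen) attack of the acetyl CH3 on a malonate ester, the only six-membered C-acylation open to 11, is pulled through by the stabilised 1,3-dione enolate; the transient stereocentres (racemic diastereomer mixture) are erased in step 7.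

**Step 7**
Reactants: 12 1-tert-butyl 3-methyl 2-[6-(benzyloxy)-1-benzofuran-2-yl]-4,6-dioxocyclohexane-1,3-dicarboxylate
Product: 13 1-tert-butyl 3-methyl 2-[6-(benzyloxy)-1-benzofuran-2-yl]-4,6-dihydroxybenzene-1,3-dicarboxylate
Conditions: DDQ (1.2 equiv), 1,4-dioxane, rt → 60 °C
Reagents that add atoms: none
Why: Quinone dehydrogenation; the ring C–H that carries the benzofuran is allylic to both β-keto-ester enols and heterobenzylic, so hydride abstraction is easy and tautomerisation gives the electron-poor resorcinol, which DDQ does not attack further.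

**Step 8**
Reactants: 13 1-tert-butyl 3-methyl 2-[6-(benzyloxy)-1-benzofuran-2-yl]-4,6-dihydroxybenzene-1,3-dicarboxylate
Product: 14 1-tert-butyl 3-methyl 4,6-dihydroxy-2-(6-hydroxy-1-benzofuran-2-yl)benzene-1,3-dicarboxylate
Conditions: H2 (1 atm), 10% Pd/C, EtOAc, rt
Reagents that add atoms: none
Why: Hydrogenolysis of the benzyl ether, done while the molecule still has no olefin; the hindered 2-arylbenzofuran is not reduced at 1 atm.

**Step 9**
Reactants: 14 1-tert-butyl 3-methyl 4,6-dihydroxy-2-(6-hydroxy-1-benzofuran-2-yl)benzene-1,3-dicarboxylate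
Product: 15 1-tert-butyl 3-methyl 4,6-bis[(triisopropylsilyl)oxy]-2-{6-[(triisopropylsilyl)oxy]-1-benzofuran-2-yl}benzene-1,3-dicarboxylate
Conditions: TIPSCl (4 equiv), imidazole, DMAP (cat.), DMF, 50 °C
Reagents that add atoms: triisopropylsilyl chloride, CC(C)[Si](Cl)(C(C)C)C(C)C
Why: Silyl ether formation on all three phenols; aryl TIPS ethers withstand TFA, BH3, DIBAL-H and Grignard reagents and leave with fluoride at the end.

**Step 10**
Reactants: 15 1-tert-butyl 3-methyl 4,6-bis[(triisopropylsilyl)oxy]-2-{6-[(triisopropylsilyl)oxy]-1-benzofuran-2-yl}benzene-1,3-dicarboxylate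
Product: 16 3-(methoxycarbonyl)-4,6-bis[(triisopropylsilyl)oxy]-2-{6-[(triisopropylsilyl)oxy]-1-benzofuran-2-yl}benzoic acid
Conditions: TFA/CH2Cl2 (1:4), 0 °C → rt
Reagents that add atoms: none
Why: Acidolysis (E1 loss of isobutene) cleaves only the tert-butyl ester, which tells the two carboxyl carbons apart; the methyl ester and aryl TIPS ethers are inert to anhydrous TFA.

**Step 11**
Reactants: 16 3-(methoxycarbonyl)-4,6-bis[(triisopropylsilyl)oxy]-2-{6-[(triisopropylsilyl)oxy]-1-benzofuran-2-yl}benzoic acid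
Product: 17 methyl 3-(hydroxymethyl)-4,6-bis[(triisopropylsilyl)oxy]-2-{6-[(triisopropylsilyl)oxy]-1-benzofuran-2-yl}benzoate
Conditions: BH3·THF (3 equiv), THF, 0 °C → 40 °C; MeOH, then H2O
Reagents that add atoms: none
Why: Chemoselective borane reduction of the carboxylic acid through its acyloxyborane, which leaves the hindered methyl ester and the benzofuran untouched.

**Step 12**
Reactants: 17 methyl 3-(hydroxymethyl)-4,6-bis[(triisopropylsilyl)oxy]-2-{6-[(triisopropylsilyl)oxy]-1-benzofuran-2-yl}benzoate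
Product: 18 methyl 3-(bromomethyl)-4,6-bis[(triisopropylsilyl)oxy]-2-{6-[(triisopropylsilyl)oxy]-1-benzofuran-2-yl}benzoate
Conditions: CBr4, PPh3, CH2Cl2, 0 °C (short plug, used at once)
Reagents that add atoms: carbon tetrabromide, BrC(Br)(Br)Br
Why: The Appel reaction gives the reactive benzylic bromide under neutral conditions that spare the silyl ethers.

**Step 13**
Reactants: 18 methyl 3-(bromomethyl)-4,6-bis[(triisopropylsilyl)oxy]-2-{6-[(triisopropylsilyl)oxy]-1-benzofuran-2-yl}benzoate; 19 2-methylprop-1-en-1-ylmagnesium bromide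
Product: 20 methyl 3-(3-methylbut-2-en-1-yl)-4,6-bis[(triisopropylsilyl)oxy]-2-{6-[(triisopropylsilyl)oxy]-1-benzofuran-2-yl}benzoate
Conditions: 19 (2 equiv), CuI (10 mol %), THF, −40 → 0 °C
Reagents that add atoms: none
Why: Copper-catalysed sp3–sp2 cross-coupling of a benzylic bromide with an alkenyl Grignard reagent builds the prenyl group with its double bond already in place; the di-ortho-substituted ester is ignored at low temperature.

**Step 14**
Reactants: 20 methyl 3-(3-methylbut-2-en-1-yl)-4,6-bis[(triisopropylsilyl)oxy]-2-{6-[(triisopropylsilyl)oxy]-1-benzofuran-2-yl}benzoate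
Product: 21 [3-(3-methylbut-2-en-1-yl)-4,6-bis[(triisopropylsilyl)oxy]-2-{6-[(triisopropylsilyl)oxy]-1-benzofuran-2-yl}phenyl]methanol
Conditions: DIBAL-H (3 equiv), toluene, −78 → 0 °C; aq. Rochelle salt
Reagents that add atoms: none
Why: DIBAL-H binds the carbonyl oxygen and reduces even hindered benzoates to the primary alcohol; the olefin and TIPS ethers survive.

**Step 15**
Reactants: 21 [3-(3-methylbut-2-en-1-yl)-4,6-bis[(triisopropylsilyl)oxy]-2-{6-[(triisopropylsilyl)oxy]-1-benzofuran-2-yl}phenyl]methanol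
Product: 22 3-(3-methylbut-2-en-1-yl)-4,6-bis[(triisopropylsilyl)oxy]-2-{6-[(triisopropylsilyl)oxy]-1-benzofuran-2-yl}benzaldehyde
Conditions: MnO2, CH2Cl2, rt
Reagents that add atoms: none
Why: MnO2 oxidation of an electron-rich benzylic alcohol to the aldehyde, without touching the prenyl double bond.

**Step 16**
Reactants: 22 3-(3-methylbut-2-en-1-yl)-4,6-bis[(triisopropylsilyl)oxy]-2-{6-[(triisopropylsilyl)oxy]-1-benzofuran-2-yl}benzaldehyde; 19 2-methylprop-1-en-1-ylmagnesium bromide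
Product: 24 3-methyl-1-[3-(3-methylbut-2-en-1-yl)-4,6-bis[(triisopropylsilyl)oxy]-2-{6-[(triisopropylsilyl)oxy]-1-benzofuran-2-yl}phenyl]but-2-en-1-yl acetate (racemic), via the bromomagnesium alkoxide of the corresponding allylic alcohol 23 (not isolated)
Conditions: 19 (1.5 equiv), THF, −78 → 0 °C; then Ac2O, DMAP (cat.), 0 °C → rt (crude product carried on)
Reagents that add atoms: acetic anhydride, CC(=O)OC(C)=O
Why: Grignard 1,2-addition to the aldehyde followed by in-flask acetylation of the alkoxide installs the C4 unit and a leaving group; the new stereocentre is racemic and is destroyed in step 17.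

**Step 17**
Reactants: 24 3-methyl-1-[3-(3-methylbut-2-en-1-yl)-4,6-bis[(triisopropylsilyl)oxy]-2-{6-[(triisopropylsilyl)oxy]-1-benzofuran-2-yl}phenyl]but-2-en-1-yl acetate
Product: 27 cathafuran C, via 1-[4,6-dihydroxy-2-(6-hydroxy-1-benzofuran-2-yl)-3-(3-methylbut-2-en-1-yl)phenyl]-3-methylbut-2-en-1-yl acetate 25 (not isolated), via 3-hydroxy-5-(6-hydroxy-1-benzofuran-2-yl)-4-(3-methylbut-2-en-1-yl)-6-(3-methylbut-2-en-1-ylidene)cyclohexa-2,4-dien-1-one 26 (not isolated)
Conditions: TBAF (3.5 equiv), THF (0.01 M), 0 °C → rt; AcOH quench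
Reagents that add atoms: none
Why: Fluoride desilylation frees the phenoxides, the one ortho to the side chain expels acetate (1,4-elimination) to a vinyl o-quinone methide, and oxa-6π electrocyclisation closes the 2,2-dimethyl-2H-pyran on the only adjacent oxygen under non-acidic conditions that spare the o-prenylphenol; no stereocentre remains.

**Compound list**
1 | 2,4-dihydroxybenzaldehyde | O=Cc1ccc(O)cc1O | starting material
2 | 4-(benzyloxy)-2-hydroxybenzaldehyde | O=Cc1ccc(OCc2ccccc2)cc1O | intermediate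
3 | ethyl bromoacetate | CCOC(=O)CBr | starting material
4 | ethyl 2-[5-(benzyloxy)-2-formylphenoxy]acetate | CCOC(=O)COc1cc(OCc2ccccc2)ccc1C=O | intermediate (not isolated)
5 | ethyl 6-(benzyloxy)-1-benzofuran-2-carboxylate | CCOC(=O)c1cc2ccc(OCc3ccccc3)cc2o1 | intermediate
6 | [6-(benzyloxy)-1-benzofuran-2-yl]methanol | OCc1cc2ccc(OCc3ccccc3)cc2o1 | intermediate
7 | 6-(benzyloxy)-1-benzofuran-2-carbaldehyde | O=Cc1cc2ccc(OCc3ccccc3)cc2o1 | intermediate
8 | dimethyl malonate | COC(=O)CC(=O)OC | starting material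
9 | dimethyl 2-{[6-(benzyloxy)-1-benzofuran-2-yl]methylidene}propanedioate | COC(=O)C(=Cc1cc2ccc(OCc3ccccc3)cc2o1)C(=O)OC | intermediate
10 | tert-butyl acetoacetate | CC(=O)CC(=O)OC(C)(C)C | starting material
11 | 3-tert-butyl 1,1-dimethyl 2-[6-(benzyloxy)-1-benzofuran-2-yl]-4-oxopentane-1,1,3-tricarboxylate (racemic diastereomer mixture) | COC(=O)C(C(=O)OC)C(c1cc2ccc(OCc3ccccc3)cc2o1)C(C(C)=O)C(=O)OC(C)(C)C | intermediate (not isolated)
12 | 1-tert-butyl 3-methyl 2-[6-(benzyloxy)-1-benzofuran-2-yl]-4,6-dioxocyclohexane-1,3-dicarboxylate (racemic diastereomer/enol mixture) | COC(=O)C1C(=O)CC(=O)C(C(=O)OC(C)(C)C)C1c1cc2ccc(OCc3ccccc3)cc2o1 | intermediate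
13 | 1-tert-butyl 3-methyl 2-[6-(benzyloxy)-1-benzofuran-2-yl]-4,6-dihydroxybenzene-1,3-dicarboxylate | COC(=O)c1c(O)cc(O)c(C(=O)OC(C)(C)C)c1-c1cc2ccc(OCc3ccccc3)cc2o1 | intermediate
14 | 1-tert-butyl 3-methyl 4,6-dihydroxy-2-(6-hydroxy-1-benzofuran-2-yl)benzene-1,3-dicarboxylate | COC(=O)c1c(O)cc(O)c(C(=O)OC(C)(C)C)c1-c1cc2ccc(O)cc2o1 | intermediate
15 | 1-tert-butyl 3-methyl 4,6-bis(TIPS-oxy)-2-[6-(TIPS-oxy)-1-benzofuran-2-yl]benzene-1,3-dicarboxylate | COC(=O)c1c(O[Si](C(C)C)(C(C)C)C(C)C)cc(O[Si](C(C)C)(C(C)C)C(C)C)c(C(=O)OC(C)(C)C)c1-c1cc2ccc(O[Si](C(C)C)(C(C)C)C(C)C)cc2o1 | intermediate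
16 | 3-(methoxycarbonyl)-4,6-bis(TIPS-oxy)-2-[6-(TIPS-oxy)-1-benzofuran-2-yl]benzoic acid | COC(=O)c1c(O[Si](C(C)C)(C(C)C)C(C)C)cc(O[Si](C(C)C)(C(C)C)C(C)C)c(C(=O)O)c1-c1cc2ccc(O[Si](C(C)C)(C(C)C)C(C)C)cc2o1 | intermediate
17 | methyl 3-(hydroxymethyl)-4,6-bis(TIPS-oxy)-2-[6-(TIPS-oxy)-1-benzofuran-2-yl]benzoate | COC(=O)c1c(O[Si](C(C)C)(C(C)C)C(C)C)cc(O[Si](C(C)C)(C(C)C)C(C)C)c(CO)c1-c1cc2ccc(O[Si](C(C)C)(C(C)C)C(C)C)cc2o1 | intermediate
18 | methyl 3-(bromomethyl)-4,6-bis(TIPS-oxy)-2-[6-(TIPS-oxy)-1-benzofuran-2-yl]benzoate | COC(=O)c1c(O[Si](C(C)C)(C(C)C)C(C)C)cc(O[Si](C(C)C)(C(C)C)C(C)C)c(CBr)c1-c1cc2ccc(O[Si](C(C)C)(C(C)C)C(C)C)cc2o1 | intermediate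
19 | 2-methylprop-1-en-1-ylmagnesium bromide (commercial THF solution) | CC(C)=C[Mg]Br | starting material
20 | methyl 3-(3-methylbut-2-en-1-yl)-4,6-bis(TIPS-oxy)-2-[6-(TIPS-oxy)-1-benzofuran-2-yl]benzoate | COC(=O)c1c(O[Si](C(C)C)(C(C)C)C(C)C)cc(O[Si](C(C)C)(C(C)C)C(C)C)c(CC=C(C)C)c1-c1cc2ccc(O[Si](C(C)C)(C(C)C)C(C)C)cc2o1 | intermediate
21 | [3-(3-methylbut-2-en-1-yl)-4,6-bis(TIPS-oxy)-2-[6-(TIPS-oxy)-1-benzofuran-2-yl]phenyl]methanol | OCc1c(O[Si](C(C)C)(C(C)C)C(C)C)cc(O[Si](C(C)C)(C(C)C)C(C)C)c(CC=C(C)C)c1-c1cc2ccc(O[Si](C(C)C)(C(C)C)C(C)C)cc2o1 | intermediate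
22 | 3-(3-methylbut-2-en-1-yl)-4,6-bis(TIPS-oxy)-2-[6-(TIPS-oxy)-1-benzofuran-2-yl]benzaldehyde | O=Cc1c(O[Si](C(C)C)(C(C)C)C(C)C)cc(O[Si](C(C)C)(C(C)C)C(C)C)c(CC=C(C)C)c1-c1cc2ccc(O[Si](C(C)C)(C(C)C)C(C)C)cc2o1 | intermediate
23 | bromomagnesium 3-methyl-1-[3-(3-methylbut-2-en-1-yl)-4,6-bis(TIPS-oxy)-2-[6-(TIPS-oxy)-1-benzofuran-2-yl]phenyl]but-2-en-1-olate (racemic) | CC(C)=CC(O[Mg]Br)c1c(O[Si](C(C)C)(C(C)C)C(C)C)cc(O[Si](C(C)C)(C(C)C)C(C)C)c(CC=C(C)C)c1-c1cc2ccc(O[Si](C(C)C)(C(C)C)C(C)C)cc2o1 | intermediate (not isolated)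
24 | 3-methyl-1-[3-(3-methylbut-2-en-1-yl)-4,6-bis(TIPS-oxy)-2-[6-(TIPS-oxy)-1-benzofuran-2-yl]phenyl]but-2-en-1-yl acetate (racemic) | CC(=O)OC(C=C(C)C)c1c(O[Si](C(C)C)(C(C)C)C(C)C)cc(O[Si](C(C)C)(C(C)C)C(C)C)c(CC=C(C)C)c1-c1cc2ccc(O[Si](C(C)C)(C(C)C)C(C)C)cc2o1 | intermediate
25 | 1-[4,6-dihydroxy-2-(6-hydroxy-1-benzofuran-2-yl)-3-(3-methylbut-2-en-1-yl)phenyl]-3-methylbut-2-en-1-yl acetate (racemic) | CC(=O)OC(C=C(C)C)c1c(O)cc(O)c(CC=C(C)C)c1-c1cc2ccc(O)cc2o1 | intermediate (not isolated)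
26 | 3-hydroxy-5-(6-hydroxy-1-benzofuran-2-yl)-4-(3-methylbut-2-en-1-yl)-6-(3-methylbut-2-en-1-ylidene)cyclohexa-2,4-dien-1-one (o-quinone methide) | O=C1C=C(O)C(CC=C(C)C)=C(c2cc3ccc(O)cc3o2)C1=CC=C(C)C | intermediate (not isolated)
27 | cathafuran C, 5-(6-hydroxy-1-benzofuran-2-yl)-2,2-dimethyl-6-(3-methylbut-2-en-1-yl)-2H-chromen-7-ol (achiral) | CC(C)=CCc1c(O)cc2c(c1-c1cc3ccc(O)cc3o1)C=CC(C)(C)O2 | target

**Totals**
Total step count: 17. Longest linear sequence: 17 steps (1 → 27). The partners 3, 8, 10 and 19 are bought.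

**Steps most likely to fail**

Step 6 (Michael/Dieckmann annulation). The bulky donor 10 may add sluggishly or reversibly, and free methoxide can deacetylate 11 (retro-Claisen) before the ring closes. The fallback sets out from 7 and comes back at 12, and it swaps the roles of the two C–H acids. Knoevenagel condensation of 7 with 10 (piperidine/AcOH, toluene, Dean–Stark) gives tert-butyl 2-acetyl-3-[6-(benzyloxy)-1-benzofuran-2-yl]prop-2-enoate F1 (E/Z mixture), a more electrophilic acceptor. The small nucleophile 8 is then added with catalytic DBU in THF at 0 °C, so the conjugate addition now forms the other C–C bond to the benzofuranyl carbon. Compound 11 is isolated this time and closed in a separate operation with NaH in refluxing THF. No free alkoxide is present there beyond what the product enolate consumes, and this gives 12.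

Step 7 (DDQ aromatisation). The strongly enolised 1,3-dione can add to DDQ as a carbon nucleophile instead of being dehydrogenated. The fallback sets out from 5 and comes back at 13. It brings the benzofuranyl carbon in at the acyl oxidation level, so no oxidant is needed.
- Saponification of 5 (LiOH, THF/H2O) gives 6-(benzyloxy)-1-benzofuran-2-carboxylic acid F2.
- Oxalyl chloride with catalytic DMF gives 6-(benzyloxy)-1-benzofuran-2-carbonyl chloride F3.
- C-acylation of 8 (MgCl2, Et3N, MeCN) gives dimethyl 2-[6-(benzyloxy)-1-benzofuran-2-carbonyl]propanedioate F4.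
- POCl3/Bu3N converts the enol of F4 into dimethyl 2-{[6-(benzyloxy)-1-benzofuran-2-yl]chloromethylidene}propanedioate F5.
- The sodium enolate of 10 adds to F5 and expels chloride (conjugate addition–elimination). This gives 3-tert-butyl 1,1-dimethyl 2-[6-(benzyloxy)-1-benzofuran-2-yl]-4-oxopent-1-ene-1,1,3-tricarboxylate F6.
- NaOMe/MeOH closes F6 by the same Dieckmann reaction, and the product tautomerises directly to 13.

Step 17 (desilylation/o-quinone methide/electrocyclisation cascade). The labile acetate 24 may decompose, or the quinone methide may be trapped intermolecularly. The fallback sets out from 22 and comes back at 27. It replaces the pericyclic closure by an ionic oxa-Michael ring closure.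
- Addition of 19 to 22 with aqueous NH4Cl quench of 23 gives 3-methyl-1-[3-(3-methylbut-2-en-1-yl)-4,6-bis(TIPS-oxy)-2-[6-(TIPS-oxy)-1-benzofuran-2-yl]phenyl]but-2-en-1-ol F7.
- MnO2 oxidises F7 to 3-methyl-1-[3-(3-methylbut-2-en-1-yl)-4,6-bis(TIPS-oxy)-2-[6-(TIPS-oxy)-1-benzofuran-2-yl]phenyl]but-2-en-1-one F8.
- TBAF strips the silyl groups to 1-[4,6-dihydroxy-2-(6-hydroxy-1-benzofuran-2-yl)-3-(3-methylbut-2-en-1-yl)phenyl]-3-methylbut-2-en-1-one F9.
- The ortho phenoxide of F9 adds to the enone in the flask to give 7-hydroxy-5-(6-hydroxy-1-benzofuran-2-yl)-2,2-dimethyl-6-(3-methylbut-2-en-1-yl)chroman-4-one F10.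
- NaBH4 gives 5-(6-hydroxy-1-benzofuran-2-yl)-2,2-dimethyl-6-(3-methylbut-2-en-1-yl)chromane-4,7-diol F11.
- This very electron-rich benzylic alcohol loses water with catalytic PPTS in warm toluene to give 27.

**Further compounds**
F1 | step 6 | tert-butyl 2-acetyl-3-[6-(benzyloxy)-1-benzofuran-2-yl]prop-2-enoate (E/Z mixture) | CC(=O)C(=Cc1cc2ccc(OCc3ccccc3)cc2o1)C(=O)OC(C)(C)C
F2 | step 7 | 6-(benzyloxy)-1-benzofuran-2-carboxylic acid | OC(=O)c1cc2ccc(OCc3ccccc3)cc2o1
F3 | step 7 | 6-(benzyloxy)-1-benzofuran-2-carbonyl chloride | ClC(=O)c1cc2ccc(OCc3ccccc3)cc2o1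
F4 | step 7 | dimethyl 2-[6-(benzyloxy)-1-benzofuran-2-carbonyl]propanedioate | COC(=O)C(C(=O)OC)C(=O)c1cc2ccc(OCc3ccccc3)cc2o1
F5 | step 7 | dimethyl 2-{[6-(benzyloxy)-1-benzofuran-2-yl]chloromethylidene}propanedioate | COC(=O)C(C(=O)OC)=C(Cl)c1cc2ccc(OCc3ccccc3)cc2o1
F6 | step 7 | 3-tert-butyl 1,1-dimethyl 2-[6-(benzyloxy)-1-benzofuran-2-yl]-4-oxopent-1-ene-1,1,3-tricarboxylate (racemic) | COC(=O)C(C(=O)OC)=C(c1cc2ccc(OCc3ccccc3)cc2o1)C(C(C)=O)C(=O)OC(C)(C)C
F7 | step 17 | 3-methyl-1-[3-(3-methylbut-2-en-1-yl)-4,6-bis(TIPS-oxy)-2-[6-(TIPS-oxy)-1-benzofuran-2-yl]phenyl]but-2-en-1-ol (racemic) | CC(C)=CC(O)c1c(O[Si](C(C)C)(C(C)C)C(C)C)cc(O[Si](C(C)C)(C(C)C)C(C)C)c(CC=C(C)C)c1-c1cc2ccc(O[Si](C(C)C)(C(C)C)C(C)C)cc2o1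
F8 | step 17 | 3-methyl-1-[3-(3-methylbut-2-en-1-yl)-4,6-bis(TIPS-oxy)-2-[6-(TIPS-oxy)-1-benzofuran-2-yl]phenyl]but-2-en-1-one | CC(C)=CC(=O)c1c(O[Si](C(C)C)(C(C)C)C(C)C)cc(O[Si](C(C)C)(C(C)C)C(C)C)c(CC=C(C)C)c1-c1cc2ccc(O[Si](C(C)C)(C(C)C)C(C)C)cc2o1
F9 | step 17 | 1-[4,6-dihydroxy-2-(6-hydroxy-1-benzofuran-2-yl)-3-(3-methylbut-2-en-1-yl)phenyl]-3-methylbut-2-en-1-one | CC(C)=CC(=O)c1c(O)cc(O)c(CC=C(C)C)c1-c1cc2ccc(O)cc2o1
F10 | step 17 | 7-hydroxy-5-(6-hydroxy-1-benzofuran-2-yl)-2,2-dimethyl-6-(3-methylbut-2-en-1-yl)chroman-4-one | CC(C)=CCc1c(O)cc2c(c1-c1cc3ccc(O)cc3o1)C(=O)CC(C)(C)O2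
F11 | step 17 | 5-(6-hydroxy-1-benzofuran-2-yl)-2,2-dimethyl-6-(3-methylbut-2-en-1-yl)chromane-4,7-diol (racemic) | CC(C)=CCc1c(O)cc2c(c1-c1cc3ccc(O)cc3o1)C(O)CC(C)(C)O2
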